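Numbering (germacrane): C1H=C10(Me)–C9H2–C8H(O‑vanilloyl)–C7H(iPr)–C6H(OH)–C5H=C4(Me)–C3H2–C2H2–C1. Retrosynthetic cuts, in order: the vanillate C–O bond at O8, the doubly allylic ring bond C2–C3, C1=C10, C8–C9, C6–C7.
Enabling feature: C2–C3 is the central σ‑bond of a (Z,Z)‑1,5‑diene. Because C1=C10 is Z, C2 lies cis to C9 and 1,5 to O8, so an O8–SO2–C2 bridge fits a seven‑membered ring (O8, S, C2, C1, C10, C9, C8).
This sultone serves at once as tether, as mask for O8, as lock for the Z olefin and as carbanion‑stabilising group at C2. Its anion closes the ten‑membered ring on the Z‑allylic bromide at C3; excision of SO2 then frees only O8–H for acylation.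
Forward order: chain C3–C8 (aldol), C9/C10 (methallylboration), seven‑membered sultone (RCM), ten‑membered carbocycle (bicyclo[5.3.2] sultone), loss of SO2, esterification, desilylation.
Stereochemistry: C6 and C7 come from an Evans syn aldol ((R)‑benzyloxazolidinone) and C8 from a reagent‑controlled Brown methallylboration. C4=C5 (Z) comes from the anti carbomagnesiation of propargyl alcohol and C1=C10 (Z) from the ring size in the RCM.

Key step: step 12

Remark: 7, prop‑2‑ene‑1‑sulfonyl chloride, methallylmagnesium chloride and (+)‑B‑methoxydiisopinocampheylborane are taken as commercial. The C2 centre of 18 is of no consequence, since it becomes CH2 in step 13.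

Step 1
Reactants: 1 prop‑2‑yn‑1‑ol
Product: 3 (Z)‑3‑iodo‑2‑methylprop‑2‑en‑1‑ol, via alkenylmagnesium alkoxide 2 (not isolated)
Conditions: MeMgBr (2.5 equiv), CuI (10 mol %), THF/Et2O, −10 °C to rt; I2, −10 °C; H2O
Reagents that add atoms: methylmagnesium bromide C[Mg]Br; iodine II
Why: Copper‑catalysed carbomagnesiation of the propargylic alkoxide is an anti addition because magnesium ends chelated in the five‑membered ring 2, and stereoretentive iodinolysis then places I cis to CH2OH, which fixes the Z geometry of C4=C5.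

Step 2
Reactants: 3 (Z)‑3‑iodo‑2‑methylprop‑2‑en‑1‑ol
Product: 4 (Z)‑tert‑butyl[(3‑iodo‑2‑methylprop‑2‑en‑1‑yl)oxy]dimethylsilane
Conditions: TBSCl, imidazole, CH2Cl2, 0 °C to rt
Reagents that add atoms: tert‑butyldimethylsilyl chloride CC(C)(C)[Si](C)(C)Cl
Why: Imidazole‑promoted silylation masks the primary allylic alcohol (O on C3) for the organolithium step and marks the later leaving‑group site.

Step 3
Reactants: 4 (Z)‑vinyl iodide silyl ether
Product: 6 (Z)‑4‑(tert‑butyldimethylsilyloxy)‑3‑methylbut‑2‑enal, via Z‑alkenyllithium 5 (not isolated)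
Conditions: t‑BuLi (2.0 equiv), Et2O, −78 °C; DMF, −78 to 0 °C; H2O
Reagents that add atoms: N,N‑dimethylformamide CN(C)C=O
Why: Iodine–lithium exchange is stereoretentive at −78 °C in ether, and formylation of 5 with DMF (Bouveault aldehyde synthesis) should give the Z enal carrying C3–C6.

Step 4
Reactants: 7 (R)‑4‑benzyl‑3‑(3‑methylbutanoyl)oxazolidin‑2‑one; 6 Z enal
Product: 9 (R)‑4‑benzyl‑3‑[(2R,3S,4Z)‑6‑(tert‑butyldimethylsilyloxy)‑3‑hydroxy‑5‑methyl‑2‑(propan‑2‑yl)hex‑4‑enoyl]oxazolidin‑2‑one, via dibutylboron Z‑enolate 8 (not isolated)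
Conditions: Bu2BOTf, Et3N, CH2Cl2, −78 to 0 °C; 6, −78 to −10 °C; pH 7 buffer, MeOH, H2O2, 0 °C
Reagents that add atoms: none
Why: Evans syn aldol, in which the Z boron enolate reacts through a closed Zimmerman–Traxler chair on the face away from the benzyl group, setting C7 and C6 (syn) in the sense of the target under conditions mild enough to keep the enal Z.

Step 5
Reactants: 9 aldol imide
Product: 10 (2R,3S,4Z)‑6‑(tert‑butyldimethylsilyloxy)‑3‑hydroxy‑N‑methoxy‑N,5‑dimethyl‑2‑(propan‑2‑yl)hex‑4‑enamide
Conditions: MeONHMe·HCl, AlMe3, THF, −20 to 0 °C; aq. Rochelle salt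
Reagents that add atoms: N,O‑dimethylhydroxylamine hydrochloride CNOC.Cl
Why: Aluminium‑amide transamination to the Weinreb amide is assisted by the free β‑hydroxyl and should remove the auxiliary without retro‑aldol cleavage or epimerisation.

Step 6
Reactants: 10 hydroxy Weinreb amide
Product: 11 (2R,3S,4Z)‑3,6‑bis(tert‑butyldimethylsilyloxy)‑N‑methoxy‑N,5‑dimethyl‑2‑(propan‑2‑yl)hex‑4‑enamide
Conditions: TBSOTf, 2,6‑lutidine, CH2Cl2, −78 to 0 °C
Reagents that add atoms: tert‑butyldimethylsilyl triflate CC(C)(C)[Si](C)(C)OS(=O)(=O)C(F)(F)F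
Why: Silyl triflate/lutidine silylation of the hindered allylic alcohol keeps O6 masked to the last step, which is what tells O6 from O8.

Step 7
Reactants: 11 bis‑silyl Weinreb amide
Product: 12 (2R,3S,4Z)‑3,6‑bis(tert‑butyldimethylsilyloxy)‑5‑methyl‑2‑(propan‑2‑yl)hex‑4‑enal
Conditions: DIBAL‑H, THF, −78 °C; aq. Rochelle salt
Reagents that add atoms: none
Why: Reduction of a Weinreb amide stops at the chelated tetrahedral adduct and releases the C8 aldehyde only on work‑up, and the bulky α‑isopropyl group disfavours enolisation at C7.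

Step 8
Reactants: 12 aldehyde
Product: 13 (4R,5S,6S,7Z)‑6,9‑bis(tert‑butyldimethylsilyloxy)‑2,8‑dimethyl‑5‑(propan‑2‑yl)nona‑1,7‑dien‑4‑ol (all‑syn C6/C7/C8 triad)
Conditions: (+)‑Ipc2BOMe, methallylMgCl, Et2O, −78 °C to rt; 12, −78 °C; NaOH, H2O2
Reagents that add atoms: B‑methallyldiisopinocampheylborane of the (−)‑α‑pinene series C=C(C)CB([C@H]1C[C@H]2C[C@@H]([C@@H]1C)C2(C)C)[C@H]1C[C@H]2C[C@@H]([C@@H]1C)C2(C)C, made in the flask from methallylmagnesium chloride C=C(C)C[Mg]Cl
Why: Brown asymmetric allylboration (methallyl variant) runs through a closed chair in which the Ipc ligands of this series direct attack to the aldehyde face giving the (8R) carbinol, syn to the isopropyl group, by reagent control.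

Step 9
Reactants: 13 homoallylic alcohol
Product: 14 prop‑2‑ene‑1‑sulfonate (allylsulfonate) ester of 13 at O8
Conditions: CH2=CHCH2SO2Cl, Et3N, THF, −20 to 0 °C
Reagents that add atoms: prop‑2‑ene‑1‑sulfonyl chloride C=CCS(=O)(=O)Cl
Why: Sulfonylation runs through the small, very reactive sulfene formed with Et3N, which reaches even a hindered secondary alcohol and leaves the C8–O bond and its configuration untouched.

Step 10
Reactants: 14 allylsulfonate
Product: 15 seven‑membered allylic sultone (5‑methyl‑3,6‑dihydro‑7H‑1,2‑oxathiepine 2,2‑dioxide; ring O8, S, C2, C1, C10, C9, C8) bearing the C7–C3 side chain at C8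
Conditions: (H2IMes)(PCy3)Cl2Ru=CHPh (second‑generation Grubbs catalyst, 10 mol %), CH2Cl2 (5 mM), reflux
Reagents that add atoms: none
Why: Ring‑closing metathesis of allylsulfonates of homoallylic alcohols to seven‑membered sultones is a known reaction type, a ring of this size can hold only the Z olefin (this sets C1=C10), and the trisubstituted C4=C5 is inert.

Step 11
Reactants: 15 sultone
Product: 16 sultone with a (Z)‑allylic bromide at C3 (O6 still a TBS ether)
Conditions: Ph3PBr2 (1.2 equiv), CH2Cl2, −10 to 0 °C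
Reagents that add atoms: dibromotriphenylphosphorane BrP(Br)(c1ccccc1)(c1ccccc1)c1ccccc1
Why: Ph3PBr2 turns silyl ethers directly into bromides through an alkoxyphosphonium salt; the unhindered primary allylic ether should react first by SN2 at CH2 (Z olefin kept), while the secondary O6 ether next to C7 is shielded.

Step 12
Reactants: 16 bromo sultone
Product: 18 bicyclo[5.3.2] sultone (ten‑membered Z,Z‑carbocycle bridged C2–SO2–O–C8), via lithiated sultone 17 (not isolated)
Conditions: LiHMDS (1.3 equiv), THF/DMPU, slow addition of 16 (final 1 mM), −40 to 0 °C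
Reagents that add atoms: none
Why: LiHMDS removes a C2 proton, which is both allylic and alpha to the sulfonyl group, and carbanion 17 displaces the primary allylic bromide at C3 by SN2, forming C2–C3. The closest known reaction types are the alpha‑alkylation of lithiated sultones and the macrocyclisation of allylic sulfonyl carbanions onto allylic halides used for 1,5‑dienes. The ten‑membered carbocycle (nine‑membered if counted through S–O) closes in the exo‑tet mode. The only new stereocentre, C2, is dictated by the bridge, since C3 can bond only on the sultone face that carries C7 (cis), and it is erased in step 13. Alpha rather than gamma attack is secured by charge localisation next to sulfur and the fully substituted C10, and SN2 rather than SN2' by the primary C3 against the C5 flanked by C6–OTBS. Both Z olefins survive (C1=C10 is ring‑locked, C4=C5 is untouched), and cyclisation beats oligomerisation through high dilution, the sultone holding C2 about 3 Å from C8, and the fold given by the Z olefins.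

Step 13
Reactants: 18 bicyclic sultone
Product: 20 (1(10)Z,4Z)‑6‑(tert‑butyldimethylsilyloxy)germacra‑1(10),4‑dien‑8‑ol, via lithium alkyl sulfite 19 (not isolated)
Conditions: PdCl2(dppp) (10 mol %), LiHBEt3 (3 equiv), THF, 0 °C to rt; aq. NaHCO3
Reagents that add atoms: none
Why: Proposed new method: zerovalent palladium (formed from PdCl2(dppp) and the hydride) should ionise the allylic C2–S bond, the alkoxysulfonyl group leaving as the tethered alkyl sulfite anion, a sulfur oxyanion nucleofuge of the same kind as an arenesulfinate but on a more electron‑poor sulfur; hydride then attacks the less substituted π‑allyl terminus C2, syn–anti exchange at C10 would need a tertiary σ‑palladium species so the Z olefin should hold, and work‑up hydrolyses 19 at S–O so that C8 keeps its configuration; the closest known reaction type is the palladium/LiHBEt3 desulfonylation of prenyl‑type allylic aryl sulfones, which proceeds without migration or isomerisation of the double bond.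

Step 14
Reactants: 21 vanillic acid (4‑hydroxy‑3‑methoxybenzoic acid)
Product: 23 4‑(tert‑butyldimethylsilyloxy)‑3‑methoxybenzoic acid, via bis‑silylated vanillic acid 22 (not isolated)
Conditions: TBSCl (2.3 equiv), imidazole, DMF, rt; AcOH/THF/H2O, rt
Reagents that add atoms: tert‑butyldimethylsilyl chloride CC(C)(C)[Si](C)(C)Cl
Why: Exhaustive silylation followed by selective hydrolysis of the far more labile silyl ester leaves the phenol protected and the acid free.

Step 15
Reactants: 20 macrocyclic alcohol; 23 protected vanillic acid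
Product: 24 8‑O‑[4‑(tert‑butyldimethylsilyloxy)‑3‑methoxybenzoyl] derivative of 20
Conditions: DCC, DMAP, CH2Cl2, rt to 40 °C
Reagents that add atoms: none
Why: Steglich esterification acylates the only free hydroxyl (O8–H) at oxygen, so C8 is not touched.

Step 16
Reactants: 24 bis‑silyl ester
Product: 25 (1(10)Z,4Z,6S,7R,8R)‑6‑hydroxygermacra‑1(10),4‑dien‑8‑yl 4‑hydroxy‑3‑methoxybenzoate (target)
Conditions: HF·pyridine, pyridine, THF, 0 °C to rt
Reagents that add atoms: none
Why: Buffered HF cleaves both the phenolic and the allylic silyl ether without forming an alkoxide, which avoids the 1,3‑acyl shift from O8 to O6 and is mild toward the diene.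

Compound list
1 | prop‑2‑yn‑1‑ol | C#CCO | starting material
2 | alkenylmagnesium alkoxide (five‑membered magnesacycle) | CC1=C[Mg]OC1 | intermediate
3 | (Z)‑3‑iodo‑2‑methylprop‑2‑en‑1‑ol | OC/C(C)=C\I | intermediate
4 | TBS ether of 3 | CC(C)(C)[Si](C)(C)OC/C(C)=C\I | intermediate
5 | Z‑alkenyllithium | [Li]/C=C(\CO[Si](C)(C)C(C)(C)C)C | intermediate
6 | (Z)‑4‑(TBSO)‑3‑methylbut‑2‑enal | O=C/C=C(\CO[Si](C)(C)C(C)(C)C)C | intermediate
7 | (R)‑4‑benzyl‑3‑(3‑methylbutanoyl)oxazolidin‑2‑one | CC(C)CC(=O)N1[C@H](Cc2ccccc2)COC1=O | starting material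
8 | dibutylboron Z‑enolate of 7 | CCCCB(CCCC)O/C(=C\C(C)C)N1[C@H](Cc2ccccc2)COC1=O | intermediate
9 | syn aldol imide | O=C(N1[C@H](Cc2ccccc2)COC1=O)[C@@H]([C@H](/C=C(\CO[Si](C)(C)C(C)(C)C)C)O)C(C)C | intermediate
10 | hydroxy Weinreb amide | CON(C)C(=O)[C@@H]([C@H](/C=C(\CO[Si](C)(C)C(C)(C)C)C)O)C(C)C | intermediate
11 | bis‑TBS Weinreb amide | CON(C)C(=O)[C@@H]([C@H](/C=C(\CO[Si](C)(C)C(C)(C)C)C)O[Si](C)(C)C(C)(C)C)C(C)C | intermediate
12 | C8 aldehyde | O=C[C@@H]([C@H](/C=C(\CO[Si](C)(C)C(C)(C)C)C)O[Si](C)(C)C(C)(C)C)C(C)C | intermediate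
13 | homoallylic alcohol (8R, all‑syn triad) | O[C@H](CC(C)=C)[C@@H]([C@H](/C=C(\CO[Si](C)(C)C(C)(C)C)C)O[Si](C)(C)C(C)(C)C)C(C)C | intermediate
14 | O8 allylsulfonate | C=CCS(=O)(=O)O[C@H](CC(C)=C)[C@@H]([C@H](/C=C(\CO[Si](C)(C)C(C)(C)C)C)O[Si](C)(C)C(C)(C)C)C(C)C | intermediate
15 | seven‑membered Z sultone | O=S1(=O)C/C=C(/C)C[C@@H](O1)[C@@H]([C@H](/C=C(\CO[Si](C)(C)C(C)(C)C)C)O[Si](C)(C)C(C)(C)C)C(C)C | intermediate
16 | sultone Z‑allylic bromide | O=S1(=O)C/C=C(/C)C[C@@H](O1)[C@@H]([C@H](/C=C(\CBr)C)O[Si](C)(C)C(C)(C)C)C(C)C | intermediate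
17 | C2‑lithiated sultone | O=S1(=O)C([Li])/C=C(/C)C[C@@H](O1)[C@@H]([C@H](/C=C(\CBr)C)O[Si](C)(C)C(C)(C)C)C(C)C | intermediate
18 | bicyclo[5.3.2] sultone | O=S1(=O)O[C@@H]2C/C(C)=C\[C@H]1C/C(C)=C\[C@H](O[Si](C)(C)C(C)(C)C)[C@H]2C(C)C | intermediate
19 | lithium alkyl sulfite at O8 | [Li+].[O-]S(=O)O[C@@H]1C/C(C)=C\CC/C(C)=C\[C@H](O[Si](C)(C)C(C)(C)C)[C@H]1C(C)C | intermediate
20 | 6‑O‑TBS (Z,Z)‑germacradiene‑6,8‑diol | O[C@@H]1C/C(C)=C\CC/C(C)=C\[C@H](O[Si](C)(C)C(C)(C)C)[C@H]1C(C)C | intermediate
21 | vanillic acid | COc1cc(C(=O)O)ccc1O | starting material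
22 | bis‑silylated vanillic acid | COc1cc(C(=O)O[Si](C)(C)C(C)(C)C)ccc1O[Si](C)(C)C(C)(C)C | intermediate
23 | 4‑(TBSO)‑3‑methoxybenzoic acid | COc1cc(C(=O)O)ccc1O[Si](C)(C)C(C)(C)C | intermediate
24 | bis‑silyl ester | COc1cc(C(=O)O[C@@H]2C/C(C)=C\CC/C(C)=C\[C@H](O[Si](C)(C)C(C)(C)C)[C@H]2C(C)C)ccc1O[Si](C)(C)C(C)(C)C | intermediate
25 | target | COc1cc(C(=O)O[C@@H]2C/C(C)=C\CC/C(C)=C\[C@H](O)[C@H]2C(C)C)ccc1O | target

Total step count: 16. Longest linear sequence: 15 (steps 1–13, 15, 16).

Steps most likely to fail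

Step 13. Hydride may attack sulfur or C8 before zerovalent palladium ionises the C2–S bond. The olefin face anti to sulfur may also be shielded by the C3–C7 bridge. The outcome would be loss of the C8 oxygen or no conversion. The fallback sets out from 18 and returns at 20. It replaces the metal‑templated substitution by electron‑transfer fragmentation with lithium in ethylamine/THF at −78 °C, with t‑BuOH as proton source. This cleavage is known both for allylic sulfones in 1,5‑diene synthesis and for sulfonate esters (S–O cleavage back to the alcohol). The allyl anion is protonated mainly at its less substituted end C2, and the silyl ether survives. No new compound is made.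

Step 12. Oligomerisation, SN2' closure at C5, or base‑induced elimination across C8–C9 with opening of the sultone may outrun the strained bridged closure. The fallback sets out from 13 and returns at 20, using an open‑chain aryl sulfone and only known reactions.
- Acryloyl chloride and iPr2NEt give the acrylate F1.
- RCM with the second‑generation Grubbs catalyst gives the six‑membered Z‑locked lactone F2.
- DIBAL‑H opens it to the Z diol F3.
- Corey–Kim chlorination (NCS, Me2S) converts only the primary allylic alcohol into the allylic chloride F4.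
- PhSO2Na in DMF gives the hydroxy sulfone F5.
- PivCl, DMAP and pyridine give the pivalate F6, an ester without alpha protons that is too hindered for acyl transfer to the carbanion.
- Ph3PBr2 gives the allylic bromide F7.
- LiHMDS at high dilution closes the monocyclic ring to the macrocyclic sulfone pivalate F8.
- PdCl2(dppp) with excess LiHBEt3 removes the sulfonyl group and the pivalate together to give 20.

Step 8. Poor facial selectivity or sluggish addition is possible if the reagent and the very hindered α‑isopropyl aldehyde form a mismatched pair. The fallback sets out from 12 and returns at 13, and it separates C–C bond formation from creation of the stereocentre. Methallylmagnesium chloride gives 13 together with its C8 epimer F9. Dess–Martin periodinane oxidises the mixture to the β,γ‑unsaturated ketone F10. CBS reduction ((S)‑2‑methyl‑CBS‑oxazaborolidine, catecholborane, toluene, −78 °C) distinguishes the branched C7 side from the C9 methylene and should deliver the (8R) alcohol 13.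

Further compounds
F0 | step 13 | none | none
F1 | step 12 | acrylate of 13 | C=CC(=O)O[C@H](CC(C)=C)[C@@H]([C@H](/C=C(\CO[Si](C)(C)C(C)(C)C)C)O[Si](C)(C)C(C)(C)C)C(C)C
F2 | step 12 | 4‑methyl‑5,6‑dihydro‑2H‑pyran‑2‑one lactone | O=C1C=C(C)C[C@@H](O1)[C@@H]([C@H](/C=C(\CO[Si](C)(C)C(C)(C)C)C)O[Si](C)(C)C(C)(C)C)C(C)C
F3 | step 12 | Z diol (C2–OH, C8–OH) | OC/C=C(/C)C[C@@H](O)[C@@H]([C@H](/C=C(\CO[Si](C)(C)C(C)(C)C)C)O[Si](C)(C)C(C)(C)C)C(C)C
F4 | step 12 | Z allylic chloride | ClC/C=C(/C)C[C@@H](O)[C@@H]([C@H](/C=C(\CO[Si](C)(C)C(C)(C)C)C)O[Si](C)(C)C(C)(C)C)C(C)C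
F5 | step 12 | hydroxy phenyl sulfone | O=S(=O)(c1ccccc1)C/C=C(/C)C[C@@H](O)[C@@H]([C@H](/C=C(\CO[Si](C)(C)C(C)(C)C)C)O[Si](C)(C)C(C)(C)C)C(C)C
F6 | step 12 | O8 pivalate | O=S(=O)(c1ccccc1)C/C=C(/C)C[C@@H](OC(=O)C(C)(C)C)[C@@H]([C@H](/C=C(\CO[Si](C)(C)C(C)(C)C)C)O[Si](C)(C)C(C)(C)C)C(C)C
F7 | step 12 | sulfone allylic bromide | O=S(=O)(c1ccccc1)C/C=C(/C)C[C@@H](OC(=O)C(C)(C)C)[C@@H]([C@H](/C=C(\CBr)C)O[Si](C)(C)C(C)(C)C)C(C)C
F8 | step 12 | macrocyclic sulfone pivalate (C2 epimers) | CC(C)(C)C(=O)O[C@@H]1C/C(C)=C\C(S(=O)(=O)c2ccccc2)C/C(C)=C\[C@H](O[Si](C)(C)C(C)(C)C)[C@H]1C(C)C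
F9 | step 8 | C8 epimer of 13 | O[C@@H](CC(C)=C)[C@@H]([C@H](/C=C(\CO[Si](C)(C)C(C)(C)C)C)O[Si](C)(C)C(C)(C)C)C(C)C
F10 | step 8 | β,γ‑unsaturated C8 ketone | O=C(CC(C)=C)[C@@H]([C@H](/C=C(\CO[Si](C)(C)C(C)(C)C)C)O[Si](C)(C)C(C)(C)C)C(C)C
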